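Do not judge these flasks by their first reading. In the zeta run the share of target in target plus isomer of the product, the selectivity, stands at 79.7% after 0.625 d but at 75.7% after 5.00 d, so watch where the isomer stops.

| flask | substrate | reagent | remark | time |
|---|---|---|---|---|
| zeta | 0.20 M | 1.05 equiv | run made earlier |  |
| alpha | 0.20 M | 0.53 equiv | run made earlier |  |
| gamma | 0.20 M | 0.79 equiv | run made earlier |  |
| north-east | 0.20 M (fed, over 6.0 d) | 1.05 equiv | all else is in the flask from the start; the feed brings no volume worth counting | 8.0 d |
| north-west | 0.20 M | 1.05 equiv (fed, over 6.0 d) | all else is in the flask from the start; the feed brings no volume worth counting | 8.0 d |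
| east | 0.20 M | 1.05 equiv | everything together at the start | 8.0 d |

- zeta (time / d: target / %, isomer of the product / %): 0.625: 51, 13; 1.25: 55, 14; 2.08: 56, 15; 3.00: 56, 18; 4.00: 59, 19; 5.00: 56, 18
- alpha (time / d: target / %, isomer of the product / %): 0.417: 9, 1; 0.625: 21, 3; 0.833: 23, 7; 1.25: 25, 8; 2.08: 29, 16; 3.00: 31, 16; 5.00: 31, 16
- gamma (time / d: target / %, isomer of the product / %): 0.250: 13, 3; 0.833: 41, 10; 1.25: 47, 15; 2.08: 51, 17; 3.00: 50, 16; 4.00: 49, 19; 5.00: 49, 18

(readings scatter by 1.5 percentage points)

1. the flask with the highest share of target in target plus isomer of the product ("all alike" if they lie within 1.5 percentage points) (north-east / north-west / east / all alike)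
2. share of target in target plus isomer of the product at the end, north-east
3. share of target in target plus isomer of the product at the end, north-west
4. share of target in target plus isomer of the product at the end, east

- a reading or a percentage of target counts all its forms, free or not

Read the last line of each run. As the reagent goes from 0.53 equiv to 0.79 equiv to 1.05 equiv, target ends at 31%, 49% and 56%, but the isomer ends at 16%, 18% and 18%, a spread of 2 percentage points against a scatter of 1.5 points. So freeze it. Their mean, 17.3%, a reading with that scatter, is what I call the isomer ceiling: the fraction of a charge of 0.20 M at which the isomer stops in these runs while target still differs from run to run.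

For a flask whose isomer reaches the ceiling, the share then becomes target over target plus ceiling. East repeats zeta, so I reckon it at 76.4%. If a flask turned its whole charge into target and isomer with the isomer at the ceiling, its share would be one minus the ceiling, 82.7%, and I take that as my top value for north-east. The ceiling gives no number for north-west if its isomer stays below it.

My decision for the next run is to charge the reagent at the start, feed the substrate over 6.0 d, and keep the charge at 0.20 M. The forecast also picks north-east, with 79% there, 60% in north-west and 76% in east, adding “though reagent loss over time could erode that”. Its north-east figure stands below my top value.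

    substrate + reagent + released group → target + 2 released group (k = 0.230 M⁻² min⁻¹)
    substrate + reagent → target + released group (k = 9.00 × 10⁻⁴ M⁻¹ min⁻¹)
    2 substrate → homo dimer (k = 0.00230 M⁻¹ min⁻¹)
    crystals ⇌ target, rate k4*(cs4 - [target]) while solid is left; crystals form when [target] > cs4 (solubility = 0.0540 M, k = 0.00790 min⁻¹)
    target ⇌ isomer of the product (K = 0.640, k = 5.60 × 10⁻⁴ min⁻¹)

North-east ends at 81.7%, above east at 76.5% and north-west at 61.0%, and its isomer stands at 17.4% after 8.00 d, close to the ceiling of 17.3%. A smaller charge is one change that would take a flask below the forecast's 79%: taken as a fixed amount of isomer, the ceiling at 0.12 M of substrate becomes 28.8% of the charge, and the top value falls to 71.1%. The neighbour of north-east at that charge ends with isomer at 28.8% and a share of 66.7%.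

(The runs were computed on assumed constants, noise included.)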